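**Retrosynthetic overview**

1. Target ⇒ final desilylation and N-acylation of a protected bicyclic amino epoxy-ketol with (E)-7-oxododec-2-enoic acid (hex-5-enoic acid → Weinreb ketone → cross-metathesis with acrylic acid).
2. C6-OH and 7,8-epoxide of ring B ⇒ the C8 ketone of a bicyclo[3.3.1]nonane-8,9-dione: Saegusa enone, exo epoxidation, Wharton transposition, hydroxyl-directed epoxidation.
3. Ring A (C4–C5 bond) ⇒ desymmetrising intramolecular aldol of an (S)-α-amino aldehyde onto one arm of a 2-silyloxy-2-alkylcyclohexane-1,3-dione; C3 controls C1, C4 and C5.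
4. Key fragment union (C1–C2 bond) ⇒ intermolecular Knoevenagel-type aldol condensation of cyclohexane-1,3-dione with a D-serine-derived Garner-type aldehyde, reduced in situ by Hantzsch ester, then C1 hydroxylation.
5. Ring order: ring B (bought as the dione) → ring A (aldol) → oxirane (last ring).

Convention: the bicyclo[3.3.1]nonanes are numbered C1 (oxygenated bridgehead), C2 (CH2), C3 (N-bearing CH), C4 (carbinol CH), C5 (bridgehead CH), C6–C8 (rest of ring B), C9 (bridging ketone). Ring A = C1–C5 + C9; ring B = C5–C8 + C1 + C9. "Exo" = the face of ring B syn to C9 and away from C3. Descriptors refer to this numbering; in every bicycle the C3 nitrogen is equatorial (exo) and the C4 oxygen is axial and cis to it.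

Assumption: dimethyldioxirane (acetone solution, from Oxone) and anhydrous t-BuOOH (decane solution) are treated as stock reagents.

**Step 1**
Reactants: 1 D-serine methyl ester hydrochloride
Product: 2 methyl N-(benzyloxycarbonyl)-D-serinate
Conditions: CbzCl, NaHCO3, EtOAc/H2O, 0 °C → rt
Reagents that add atoms: benzyl chloroformate, O=C(Cl)OCc1ccccc1
Why: Schotten–Baumann carbamate formation on the amine, which is far more nucleophilic than the hydroxyl; the D-serine stereocentre (future C3) is not touched.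

**Step 2**
Reactants: 2 methyl N-(benzyloxycarbonyl)-D-serinate
Product: 3 3-benzyl 4-methyl (R)-2,2-dimethyloxazolidine-3,4-dicarboxylate
Conditions: Me2C(OMe)2, BF3·OEt2 (cat.), acetone, rt
Reagents that add atoms: 2,2-dimethoxypropane, COC(C)(C)OC
Why: acid-catalysed transacetalisation closes the Garner-type N,O-isopropylidene, which masks N–H and O–H and makes the later α-amino aldehyde configurationally robust.

**Step 3**
Reactants: 3 3-benzyl 4-methyl (R)-2,2-dimethyloxazolidine-3,4-dicarboxylate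
Product: 5 benzyl (R)-4-formyl-2,2-dimethyloxazolidine-3-carboxylate, via diisobutylaluminium hemiacetal 4 (not isolated)
Conditions: i-Bu2AlH, toluene, −78 °C; MeOH, then aq. KNaC4H4O6
Reagents that add atoms: none
Why: DIBAL half-reduction of the ester, in which the tetrahedral aluminium hemiacetal survives at −78 °C and releases the aldehyde only on work-up, so there is neither over-reduction nor epimerisation.

**Step 4**
Reactants: 5 benzyl (R)-4-formyl-2,2-dimethyloxazolidine-3-carboxylate, 6 cyclohexane-1,3-dione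
Product: 8 benzyl (S)-4-[(2,6-dioxocyclohexyl)methyl]-2,2-dimethyloxazolidine-3-carboxylate, via Knoevenagel alkylidene dione 7 (not isolated)
Conditions: L-proline (10 mol %), Hantzsch ester (diethyl 2,6-dimethyl-1,4-dihydropyridine-3,5-dicarboxylate, 1.1 equiv), CH2Cl2, rt
Reagents that add atoms: none
Why: key fragment union, an intermolecular Knoevenagel-type aldol condensation of the dione enol with the aldehyde (through the proline iminium ion) that forms the C1–C2 bond, the very electrophilic alkylidene dione being reduced at once by hydride transfer from the Hantzsch ester (three-component reductive alkylation), which prevents double addition and leaves the oxazolidine stereocentre untouched.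

**Step 5**
Reactants: 8 benzyl (S)-4-[(2,6-dioxocyclohexyl)methyl]-2,2-dimethyloxazolidine-3-carboxylate
Product: 9 benzyl (S)-4-[(1-hydroxy-2,6-dioxocyclohexyl)methyl]-2,2-dimethyloxazolidine-3-carboxylate
Conditions: DMDO, acetone, 0 °C
Reagents that add atoms: dimethyldioxirane, CC1(C)OO1
Why: electrophilic α-hydroxylation in which the dioxirane epoxidises the enol of the 2-alkyl-1,3-dione and the epoxide collapses to the 2-hydroxy diketone; the new carbinol carbon lies on the mirror plane of the dione and is not yet a stereocentre.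

**Step 6**
Reactants: 9 benzyl (S)-4-[(1-hydroxy-2,6-dioxocyclohexyl)methyl]-2,2-dimethyloxazolidine-3-carboxylate
Product: 10 benzyl (S)-4-{[2,6-dioxo-1-(triethylsilyloxy)cyclohexyl]methyl}-2,2-dimethyloxazolidine-3-carboxylate
Conditions: Et3SiOTf, 2,6-lutidine, CH2Cl2, −78 → 0 °C
Reagents that add atoms: triethylsilyl trifluoromethanesulfonate, CC[Si](CC)(CC)OS(=O)(=O)C(F)(F)F
Why: silyl triflate O-silylation of the tertiary alcohol, which later stops the γ-hydroxy aldehyde from closing to a lactol and being over-oxidised.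

**Step 7**
Reactants: 10 benzyl (S)-4-{[2,6-dioxo-1-(triethylsilyloxy)cyclohexyl]methyl}-2,2-dimethyloxazolidine-3-carboxylate
Product: 11 benzyl N-{(S)-1-[2,6-dioxo-1-(triethylsilyloxy)cyclohexyl]-3-hydroxypropan-2-yl}carbamate
Conditions: BiBr3 (20 mol %), MeCN, H2O (5 equiv), rt
Reagents that add atoms: none
Why: mild Lewis-acid-catalysed hydrolysis of the N,O-acetonide frees the primary alcohol and the carbamate N–H while the benzyl carbamate and the hindered tertiary silyl ether are retained.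

**Step 8**
Reactants: 11 benzyl N-{(S)-1-[2,6-dioxo-1-(triethylsilyloxy)cyclohexyl]-3-hydroxypropan-2-yl}carbamate
Product: 12 benzyl N-{(S)-1-[2,6-dioxo-1-(triethylsilyloxy)cyclohexyl]-3-oxopropan-2-yl}carbamate
Conditions: Dess–Martin periodinane, wet CH2Cl2, 0 °C → rt; used crude
Reagents that add atoms: none
Why: Dess–Martin oxidation of the primary alcohol under non-basic conditions, the standard way to make N-carbamoyl α-amino aldehydes without epimerisation.

**Step 9**
Reactants: 12 benzyl N-{(S)-1-[2,6-dioxo-1-(triethylsilyloxy)cyclohexyl]-3-oxopropan-2-yl}carbamate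
Product: 13 benzyl N-[(1S,3S,4R,5R)-4-hydroxy-8,9-dioxo-1-(triethylsilyloxy)bicyclo[3.3.1]nonan-3-yl]carbamate
Conditions: (+)-camphor-10-sulfonic acid (20 mol %), CH2Cl2, 0 °C → rt
Reagents that add atoms: none
Why: acid-catalysed intramolecular aldol addition (6-enolendo-exo-trig) that desymmetrises the dione, since only the ketone arm whose chair transition state keeps C3–NHCbz equatorial reacts (C3 thereby sets C1 and C5) and the hydrogen-bonded closed transition state (enol O–H to aldehyde O) is expected to place the new C4 hydroxyl axial and cis to nitrogen, dehydration being blocked because it would need a bridgehead alkene.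

**Step 10**
Reactants: 13 benzyl N-[(1S,3S,4R,5R)-4-hydroxy-8,9-dioxo-1-(triethylsilyloxy)bicyclo[3.3.1]nonan-3-yl]carbamate
Product: 14 benzyl N-[(1S,3S,4R,5R)-8,9-dioxo-1,4-bis(triethylsilyloxy)bicyclo[3.3.1]nonan-3-yl]carbamate
Conditions: Et3SiOTf, 2,6-lutidine, CH2Cl2, −78 °C
Reagents that add atoms: triethylsilyl trifluoromethanesulfonate, CC[Si](CC)(CC)OS(=O)(=O)C(F)(F)F
Why: O-silylation of the secondary ketol hydroxyl so that it cannot undergo retro-aldol cleavage in the basic steps that follow.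

**Step 11**
Reactants: 14 benzyl N-[(1S,3S,4R,5R)-8,9-dioxo-1,4-bis(triethylsilyloxy)bicyclo[3.3.1]nonan-3-yl]carbamate
Product: 16 benzyl N-[(1S,3S,4R,5R)-8,9-dioxo-1,4-bis(triethylsilyloxy)bicyclo[3.3.1]non-6-en-3-yl]carbamate, via trimethylsilyl enol ether 15 (not isolated)
Conditions: Me3SiOTf, Et3N, CH2Cl2, 0 °C; then Pd(OAc)2 (1.1 equiv), MeCN, rt
Reagents that add atoms: none
Why: Saegusa–Ito dehydrogenation, in which soft enolisation can only occur towards C7 (C1 is quaternary, C5 is a bridgehead) and palladium diacetate converts the silyl enol ether into the C6–C7 enone.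

**Step 12**
Reactants: 16 benzyl N-[(1S,3S,4R,5R)-8,9-dioxo-1,4-bis(triethylsilyloxy)bicyclo[3.3.1]non-6-en-3-yl]carbamate
Product: 17 benzyl N-[(1R,3S,4R,5R,6S,7S)-6,7-epoxy-8,9-dioxo-1,4-bis(triethylsilyloxy)bicyclo[3.3.1]nonan-3-yl]carbamate (exo epoxide)
Conditions: t-BuOOH, 1,8-diazabicyclo[5.4.0]undec-7-ene (DBU), CH2Cl2, 0 °C → rt
Reagents that add atoms: tert-butyl hydroperoxide, CC(C)(C)OO
Why: Weitz–Scheffer nucleophilic epoxidation in which the hydroperoxide anion adds to C6 from the exo face (ring A shields the other face), setting C6 and C7.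

**Step 13**
Reactants: 17 benzyl N-[(1R,3S,4R,5R,6S,7S)-6,7-epoxy-8,9-dioxo-1,4-bis(triethylsilyloxy)bicyclo[3.3.1]nonan-3-yl]carbamate
Product: 19 benzyl N-[(1S,3S,4R,5R,6R)-6-hydroxy-9-oxo-1,4-bis(triethylsilyloxy)bicyclo[3.3.1]non-7-en-3-yl]carbamate, via epoxy hydrazone 18 (not isolated)
Conditions: N2H4·H2O, AcOH (cat.), MeOH, 0 °C → rt
Reagents that add atoms: none
Why: Wharton transposition, in which the C8 hydrazone opens the epoxide to an alkenyl diazene that loses N2, leaving the C7=C8 alkene and the C6 alcohol, whose C–O bond is never broken and therefore stays exo (axial).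

**Step 14**
Reactants: 19 benzyl N-[(1S,3S,4R,5R,6R)-6-hydroxy-9-oxo-1,4-bis(triethylsilyloxy)bicyclo[3.3.1]non-7-en-3-yl]carbamate
Product: 20 benzyl N-[(1S,3S,4R,5R,6S,7S,8S)-7,8-epoxy-6-hydroxy-9-oxo-1,4-bis(triethylsilyloxy)bicyclo[3.3.1]nonan-3-yl]carbamate
Conditions: VO(acac)2 (5 mol %), t-BuOOH, CH2Cl2, 0 °C → rt
Reagents that add atoms: tert-butyl hydroperoxide, CC(C)(C)OO
Why: hydroxyl-directed vanadium-catalysed epoxidation of the allylic alcohol, which delivers oxygen syn to the axial C6–OH (also the sterically open exo face) and so sets C7 and C8 with the epoxide cis to the hydroxyl.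

**Step 15**
Reactants: 20 benzyl N-[(1S,3S,4R,5R,6S,7S,8S)-7,8-epoxy-6-hydroxy-9-oxo-1,4-bis(triethylsilyloxy)bicyclo[3.3.1]nonan-3-yl]carbamate
Product: 21 (1S,3S,4R,5R,6S,7S,8S)-3-amino-7,8-epoxy-6-hydroxy-1,4-bis(triethylsilyloxy)bicyclo[3.3.1]nonan-9-one
Conditions: H2 (1 atm), Pd/C (10 %), EtOAc, rt; used at once
Reagents that add atoms: none
Why: neutral hydrogenolysis of the benzyl carbamate, to which the isolated epoxide, the ketone and the silyl ethers are inert.

**Step 16**
Reactants: 22 hex-5-enoic acid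
Product: 24 N-methoxy-N-methylhex-5-enamide, via hex-5-enoyl imidazole 23 (not isolated)
Conditions: CDI, CH2Cl2, rt; then MeNH(OMe)·HCl
Reagents that add atoms: N,O-dimethylhydroxylamine hydrochloride, CNOC.Cl
Why: acyl transfer in which carbonyldiimidazole activates the acid as its acyl imidazole and this is aminolysed to the Weinreb amide.

**Step 17**
Reactants: 24 N-methoxy-N-methylhex-5-enamide, 25 pentylmagnesium bromide
Product: 27 undec-1-en-6-one, via magnesium chelate 26 (not isolated)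
Conditions: n-C5H11MgBr, THF, 0 °C; then 1 M HCl
Reagents that add atoms: none
Why: Weinreb ketone synthesis, in which the Grignard adduct is held as a stable five-membered magnesium chelate until acidic work-up, so no tertiary alcohol forms.

**Step 18**
Reactants: 27 undec-1-en-6-one, 28 acrylic acid
Product: 29 (E)-7-oxododec-2-enoic acid
Conditions: second-generation Hoveyda–Grubbs catalyst, RuCl2(SIMes)(=CH-C6H4-2-O-i-Pr) (5 mol %), CH2Cl2, 40 °C
Reagents that add atoms: none
Why: olefin cross-metathesis of the terminal alkene with the electron-poor partner acrylic acid, which does not homodimerise and gives the conjugated (E)-acid under thermodynamic control.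

**Step 19**
Reactants: 21 (1S,3S,4R,5R,6S,7S,8S)-3-amino-7,8-epoxy-6-hydroxy-1,4-bis(triethylsilyloxy)bicyclo[3.3.1]nonan-9-one, 29 (E)-7-oxododec-2-enoic acid
Product: 31 (E)-N-[(1S,3S,4R,5R,6S,7S,8S)-7,8-epoxy-6-hydroxy-9-oxo-1,4-bis(triethylsilyloxy)bicyclo[3.3.1]nonan-3-yl]-7-oxododec-2-enamide, via benzotriazolyl ester 30 (not isolated)
Conditions: EDC·HCl, 1-hydroxybenzotriazole (HOBt), CH2Cl2, 0 °C → rt
Reagents that add atoms: none
Why: carbodiimide/HOBt amide coupling in which the primary amine is acylated by the benzotriazolyl ester much faster than the hindered secondary C6 hydroxyl.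

**Step 20**
Reactants: 31 (E)-N-[(1S,3S,4R,5R,6S,7S,8S)-7,8-epoxy-6-hydroxy-9-oxo-1,4-bis(triethylsilyloxy)bicyclo[3.3.1]nonan-3-yl]-7-oxododec-2-enamide
Product: 32 target
Conditions: HF·pyridine, pyridine, THF, 0 °C → rt
Reagents that add atoms: none
Why: fluoride-driven cleavage of both triethylsilyl ethers with buffered HF·pyridine, conditions under which the epoxide, the β-ketol and the enamide survive and no stereocentre is touched.

**Compound list**

1 | D-serine methyl ester hydrochloride | Cl.COC(=O)[C@H](N)CO | starting material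
2 | methyl N-(benzyloxycarbonyl)-D-serinate | COC(=O)[C@H](NC(=O)OCc1ccccc1)CO | intermediate
3 | 3-benzyl 4-methyl (R)-2,2-dimethyloxazolidine-3,4-dicarboxylate | COC(=O)[C@H]1COC(C)(C)N1C(=O)OCc1ccccc1 | intermediate
4 | diisobutylaluminium hemiacetal of 3 (hemiacetal carbon unassigned) | COC(O[Al](CC(C)C)CC(C)C)[C@H]1COC(C)(C)N1C(=O)OCc1ccccc1 | intermediate (not isolated)
5 | benzyl (R)-4-formyl-2,2-dimethyloxazolidine-3-carboxylate | O=C[C@H]1COC(C)(C)N1C(=O)OCc1ccccc1 | intermediate
6 | cyclohexane-1,3-dione | O=C1CCCC(=O)C1 | starting material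
7 | benzyl (S)-4-[(2,6-dioxocyclohexylidene)methyl]-2,2-dimethyloxazolidine-3-carboxylate | O=C1CCCC(=O)C1=C[C@H]1COC(C)(C)N1C(=O)OCc1ccccc1 | intermediate (not isolated)
8 | benzyl (S)-4-[(2,6-dioxocyclohexyl)methyl]-2,2-dimethyloxazolidine-3-carboxylate (drawn as diketone; enolised in solution) | O=C1CCCC(=O)C1C[C@H]1COC(C)(C)N1C(=O)OCc1ccccc1 | intermediate
9 | benzyl (S)-4-[(1-hydroxy-2,6-dioxocyclohexyl)methyl]-2,2-dimethyloxazolidine-3-carboxylate | O=C1CCCC(=O)C1(O)C[C@H]1COC(C)(C)N1C(=O)OCc1ccccc1 | intermediate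
10 | benzyl (S)-4-{[2,6-dioxo-1-(triethylsilyloxy)cyclohexyl]methyl}-2,2-dimethyloxazolidine-3-carboxylate | CC[Si](CC)(CC)OC1(C[C@H]2COC(C)(C)N2C(=O)OCc2ccccc2)C(=O)CCCC1=O | intermediate
11 | benzyl N-{(S)-1-[2,6-dioxo-1-(triethylsilyloxy)cyclohexyl]-3-hydroxypropan-2-yl}carbamate | CC[Si](CC)(CC)OC1(C[C@@H](CO)NC(=O)OCc2ccccc2)C(=O)CCCC1=O | intermediate
12 | benzyl N-{(S)-1-[2,6-dioxo-1-(triethylsilyloxy)cyclohexyl]-3-oxopropan-2-yl}carbamate | CC[Si](CC)(CC)OC1(C[C@@H](C=O)NC(=O)OCc2ccccc2)C(=O)CCCC1=O | intermediate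
13 | benzyl N-[(1S,3S,4R,5R)-4-hydroxy-8,9-dioxo-1-(triethylsilyloxy)bicyclo[3.3.1]nonan-3-yl]carbamate | O=C(OCc1ccccc1)N[C@H]1C[C@@]2(O[Si](CC)(CC)CC)C(=O)[C@H](CCC2=O)[C@H]1O | intermediate
14 | benzyl N-[(1S,3S,4R,5R)-8,9-dioxo-1,4-bis(triethylsilyloxy)bicyclo[3.3.1]nonan-3-yl]carbamate | O=C(OCc1ccccc1)N[C@H]1C[C@@]2(O[Si](CC)(CC)CC)C(=O)[C@H](CCC2=O)[C@H]1O[Si](CC)(CC)CC | intermediate
15 | benzyl N-[(1S,3S,4R,5R)-9-oxo-1,4-bis(triethylsilyloxy)-8-(trimethylsilyloxy)bicyclo[3.3.1]non-7-en-3-yl]carbamate | O=C(OCc1ccccc1)N[C@H]1C[C@@]2(O[Si](CC)(CC)CC)C(=O)[C@H](CC=C2O[Si](C)(C)C)[C@H]1O[Si](CC)(CC)CC | intermediate (not isolated)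
16 | benzyl N-[(1S,3S,4R,5R)-8,9-dioxo-1,4-bis(triethylsilyloxy)bicyclo[3.3.1]non-6-en-3-yl]carbamate | O=C(OCc1ccccc1)N[C@H]1C[C@@]2(O[Si](CC)(CC)CC)C(=O)[C@H](C=CC2=O)[C@H]1O[Si](CC)(CC)CC | intermediate
17 | benzyl N-[(1R,3S,4R,5R,6S,7S)-6,7-epoxy-8,9-dioxo-1,4-bis(triethylsilyloxy)bicyclo[3.3.1]nonan-3-yl]carbamate (exo epoxide) | O=C(OCc1ccccc1)N[C@H]1C[C@@]2(O[Si](CC)(CC)CC)C(=O)[C@H]([C@@H]3O[C@@H]3C2=O)[C@H]1O[Si](CC)(CC)CC | intermediate
18 | C8 hydrazone of 17 (C=N geometry unassigned) | O=C(OCc1ccccc1)N[C@H]1C[C@@]2(O[Si](CC)(CC)CC)C(=O)[C@H]([C@@H]3O[C@@H]3C2=NN)[C@H]1O[Si](CC)(CC)CC | intermediate (not isolated)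
19 | benzyl N-[(1S,3S,4R,5R,6R)-6-hydroxy-9-oxo-1,4-bis(triethylsilyloxy)bicyclo[3.3.1]non-7-en-3-yl]carbamate (6-OH exo, axial) | O=C(OCc1ccccc1)N[C@H]1C[C@@]2(O[Si](CC)(CC)CC)C(=O)[C@H]([C@H](O)C=C2)[C@H]1O[Si](CC)(CC)CC | intermediate
20 | benzyl N-[(1S,3S,4R,5R,6S,7S,8S)-7,8-epoxy-6-hydroxy-9-oxo-1,4-bis(triethylsilyloxy)bicyclo[3.3.1]nonan-3-yl]carbamate | O=C(OCc1ccccc1)N[C@H]1C[C@@]2(O[Si](CC)(CC)CC)C(=O)[C@H]([C@H](O)[C@@H]3O[C@@H]32)[C@H]1O[Si](CC)(CC)CC | intermediate
21 | (1S,3S,4R,5R,6S,7S,8S)-3-amino-7,8-epoxy-6-hydroxy-1,4-bis(triethylsilyloxy)bicyclo[3.3.1]nonan-9-one | N[C@H]1C[C@@]2(O[Si](CC)(CC)CC)C(=O)[C@H]([C@H](O)[C@@H]3O[C@@H]32)[C@H]1O[Si](CC)(CC)CC | intermediate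
22 | hex-5-enoic acid | C=CCCCC(=O)O | starting material
23 | 1-(hex-5-enoyl)imidazole | C=CCCCC(=O)n1ccnc1 | intermediate (not isolated)
24 | N-methoxy-N-methylhex-5-enamide | C=CCCCC(=O)N(C)OC | intermediate
25 | pentylmagnesium bromide | CCCCC[Mg]Br | starting material
26 | bromomagnesium alkoxide (chelate) of the tetrahedral adduct of 24 and 25 | C=CCCCC(CCCCC)(O[Mg]Br)N(C)OC | intermediate (not isolated)
27 | undec-1-en-6-one | C=CCCCC(=O)CCCCC | intermediate
28 | acrylic acid | C=CC(=O)O | starting material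
29 | (E)-7-oxododec-2-enoic acid | CCCCCC(=O)CCC/C=C/C(=O)O | intermediate
30 | benzotriazol-1-yl (E)-7-oxododec-2-enoate | CCCCCC(=O)CCC/C=C/C(=O)On1nnc2ccccc12 | intermediate (not isolated)
31 | (E)-N-[(1S,3S,4R,5R,6S,7S,8S)-7,8-epoxy-6-hydroxy-9-oxo-1,4-bis(triethylsilyloxy)bicyclo[3.3.1]nonan-3-yl]-7-oxododec-2-enamide | CCCCCC(=O)CCC/C=C/C(=O)N[C@H]1C[C@@]2(O[Si](CC)(CC)CC)C(=O)[C@H]([C@H](O)[C@@H]3O[C@@H]32)[C@H]1O[Si](CC)(CC)CC | intermediate
32 | (E)-N-[(1S,3S,4R,5S,6S,7S,8S)-7,8-epoxy-1,4,6-trihydroxy-9-oxobicyclo[3.3.1]nonan-3-yl]-7-oxododec-2-enamide | CCCCCC(=O)CCC/C=C/C(=O)N[C@H]1C[C@@]2(O)C(=O)[C@H]([C@H](O)[C@@H]3O[C@@H]32)[C@H]1O | target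

**Totals and risks**

Total step count: 20. Longest linear sequence: 17 steps (steps 1–15, 19, 20); steps 16–18 are the three-step branch to the side-chain acid.

Steps most likely to fail:

Step 7 (acetonide hydrolysis next to the tertiary silyl ether). The risk is partial loss of the triethylsilyl ether, or ketalisation or retro-Claisen cleavage of the non-enolisable diketone. The fallback changes the protecting-group logic and sets out from hydroxy dione 9. The acetonide is hydrolysed while no silyl ether is present (AcOH/H2O 4:1, 40 °C), giving the N-Cbz amino diol F1. Both hydroxyls are then silylated (Et3SiOTf, 2,6-lutidine, CH2Cl2) to the bis(triethylsilyl) ether F2. A Swern oxidation ((COCl)2, DMSO, CH2Cl2, −78 → −30 °C, then i-Pr2NEt) cleaves and oxidises only the primary silyl ether, and the route is rejoined at aldehyde 12.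

Step 9 (desymmetrising aldol). The risks are closure to the C4 epimer (hydroxyl equatorial) and erosion of the C3 centre by enolisation of the amino aldehyde; the C4 outcome is predicted from the transition-state model, not from a close precedent. The fallback sets the C4 configuration by substitution instead of by the aldol transition state and sets out from aldehyde 12. Whatever conditions close the ring cleanly are used, and the equatorial C4-epimeric ketol F3 is taken on. Mitsunobu inversion with chloroacetic acid (PPh3, DIAD, THF, 0 °C) gives the axial chloroacetate F4; SN2 attack comes from the open axial side and elimination is impossible at the bridgehead. Mild methanolysis (Et3N, MeOH, 0 °C) rejoins the route at ketol 13.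

Step 13 (Wharton transposition). The risk is that hydrazine attacks the C9 ketone or triggers retro-Claisen cleavage of the 1,3-diketone, or that the hindered C8 hydrazone forms slowly. The fallback replaces the epoxy-ketone transposition by deoxygenation and allylic oxidation and sets out from diketone 14. KN(SiMe3)2 (2.2 equiv) and PhNTf2 in THF at −78 °C give the C7–C8 enol triflate F5, since only C7 can be deprotonated. Reduction with Pd(OAc)2/PPh3, HCO2H and n-Bu3N in DMF at 60 °C gives the C7–C8 alkene F6. Allylic hydroxylation with SeO2 (cat.)/t-BuOOH in CH2Cl2 (ene reaction, then a [2,3]-shift on the exo face) installs the axial C6 hydroxyl and rejoins the route at allylic alcohol 19.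

**Further compounds**

F1 | step 7 | benzyl N-[(S)-1-hydroxy-3-(1-hydroxy-2,6-dioxocyclohexyl)propan-2-yl]carbamate | O=C1CCCC(=O)C1(O)C[C@@H](CO)NC(=O)OCc1ccccc1
F2 | step 7 | benzyl N-{(S)-1-[2,6-dioxo-1-(triethylsilyloxy)cyclohexyl]-3-(triethylsilyloxy)propan-2-yl}carbamate | CC[Si](CC)(CC)OC[C@H](CC1(O[Si](CC)(CC)CC)C(=O)CCCC1=O)NC(=O)OCc1ccccc1
F3 | step 9 | benzyl N-[(1S,3S,4S,5R)-4-hydroxy-8,9-dioxo-1-(triethylsilyloxy)bicyclo[3.3.1]nonan-3-yl]carbamate (C4 epimer of 13) | O=C(OCc1ccccc1)N[C@H]1C[C@@]2(O[Si](CC)(CC)CC)C(=O)[C@H](CCC2=O)[C@@H]1O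
F4 | step 9 | (1S,3S,4R,5R)-3-(benzyloxycarbonylamino)-8,9-dioxo-1-(triethylsilyloxy)bicyclo[3.3.1]nonan-4-yl chloroacetate | O=C(OCc1ccccc1)N[C@H]1C[C@@]2(O[Si](CC)(CC)CC)C(=O)[C@H](CCC2=O)[C@H]1OC(=O)CCl
F5 | step 13 | (1S,3S,4R,5R)-3-(benzyloxycarbonylamino)-9-oxo-1,4-bis(triethylsilyloxy)bicyclo[3.3.1]non-7-en-8-yl trifluoromethanesulfonate | O=C(OCc1ccccc1)N[C@H]1C[C@@]2(O[Si](CC)(CC)CC)C(=O)[C@H](CC=C2OS(=O)(=O)C(F)(F)F)[C@H]1O[Si](CC)(CC)CC
F6 | step 13 | benzyl N-[(1S,3S,4R,5R)-9-oxo-1,4-bis(triethylsilyloxy)bicyclo[3.3.1]non-7-en-3-yl]carbamate | O=C(OCc1ccccc1)N[C@H]1C[C@@]2(O[Si](CC)(CC)CC)C(=O)[C@H](CC=C2)[C@H]1O[Si](CC)(CC)CC
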